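Picture a one-step world: substrate and reagent give product one for one, and the fraction of substrate left at the stop is one minus the equivalents of reagent. The runs below refuse this.

all flasks: substrate 0.050 M; free catalyst 10 mol%; impurity 1.5 mM
- beta: reagent 0.65 equiv (in portions, 2); run made earlier; portions every 3.0 h
- gamma: reagent 2.6 equiv (in portions, 2); run made earlier; portions every 3.0 h
- flask: reagent 1.30 equiv (in portions, 2); the portions of reagent follow each other after 3.0 h, the first at the start; time 2.5 d

| run | time / d | substrate / % | product / % | catalyst intermediate B / % |
|---|---|---|---|---|
| beta | 0.250 | 34.9 | 60.3 | 2.8 |
| beta | 0.500 | 28.1 | 65.6 | 0 |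
| beta | 1.25 | 27.8 | 65.5 | 0 |
| beta | 3.00 | 28.4 | 64.8 | 0 |
| gamma | 0.417 | 7.3 | 90.7 | 3.5 |
| gamma | 1.04 | 0 | 97.3 | 2.4 |
| gamma | 2.08 | 0.2 | 99.2 | 1.8 |
| gamma | 3.00 | 0 | 98.2 | 2.8 |

(readings scatter by 0.5 percentage points)

- what may be going on: reagent + catalyst intermediate A -> catalyst intermediate B; free catalyst + impurity -> spent catalyst A; free catalyst -> spent catalyst B; substrate + free catalyst -> catalyst intermediate A; catalyst intermediate B <-> free catalyst + product
- the reaction counts as stopped when no species that holds the substrate changes by six tenths of a point or more over the second half of the time

- the state of affairs at 2.5 d: stopped, and by what, or still going (all of the substrate has reacted / it is still moving / the reagent has run out first / no working catalyst is left / forward and back rates have come level)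
- conversion of substrate at 2.5 d
- amount of product at 2.5 d, in percent of the substrate charged
- amount of catalyst intermediate B at 2.5 d, in percent of the substrate charged

Take the beta run. One-step counting leaves 35.0% of its substrate, yet the readings level off at 27.8% at 1.25 d, with product 65.5% and catalyst intermediate B 0%. Add them up: 6.70% of the substrate stands in no column.

Now follow the round. Free catalyst takes up substrate as catalyst intermediate A (A), reagent turns A into catalyst intermediate B (B), and B releases product and free catalyst. So once reagent, the limiting reagent in beta, reaches zero, each working catalyst stays parked as A with one substrate on it.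

Count the working catalyst. Impurity equals 3.00% of the substrate; let it remove free catalyst one for one as spent catalyst A, and 7.00% remains of the 10 mol% charged. This count comes from the charges, and the beta gap comes from the readings, yet they lie close together.

Reckon the fraction left, then. Call f the stall rest: one minus the equivalents minus the live catalyst. Beta gives 28.0%, close to its reading. For the flask, the same count gives a stall rest of −37.0%. A free fraction below zero is no stall at all, so I commit to full conversion in the flask. The stall rest does not split product from B, so look to the gamma readings: there B reads between 1.8% and 2.8% once substrate reads 0%.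

The forecast says all of the substrate has reacted, with conversion 99.9%, product 97.6% and B 2.3%, since the flask “should therefore behave like gamma, only slightly slower”.

In the flask, all of the substrate has reacted: conversion 100%, product 98.1%, B 1.91%.

    reagent + catalyst intermediate A → catalyst intermediate B (k = 2430 M⁻¹ h⁻¹)
    free catalyst + impurity → spent catalyst A (k = 2430 M⁻¹ h⁻¹)
    free catalyst → spent catalyst B (k = 2.19 × 10⁻⁴ h⁻¹)
    substrate + free catalyst → catalyst intermediate A (k = 187 M⁻¹ h⁻¹)
    catalyst intermediate B ⇌ free catalyst + product (K = 0.129 M, k = 2.61 h⁻¹)

Reagent in the flask still stands at 23% of its charge at 2.50 d; take the live share from the 37.0% margin, divide by the equivalents, and the stall rest gives 23.1%. Now give a neighbour flask 0.520 equiv of reagent: its stall rest turns positive, 41.0%. That neighbour ends with reagent at 0%, product 52.0%, catalyst intermediate A 7.00% of the substrate, and free substrate 41%.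

The readings come from a simulation for an exercise, and the scatter is random.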